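**Plan** (oxolane numbering of the target: O1, C2 guaiacyl, C3 CH2OH, C4 carbinol side chain, C5 H2)
1. Retrosynthesis cuts, in order: the two O–benzyl bonds and the carbinol C–H (back to aryl ketone 11); then O1–C2, with C2 joined back to C4, which gives the cyclopropyl ketone 8; then the cyclopropane bonds C2–C4 and C3–C4, which separate enal 2 (C2, C3, CH2OH carbon) from bromo keto ester 5 (C4, C5, carbinol carbon).
2. Enabling feature: the free 4-OH of the guaiacyl ring is para to benzylic C2, and the carbinol carbon on C4 can be held as a ketone. C2 (donor end, as a para-quinone methide) and C4 (acceptor end, as an enolate) are then 1,3-related as in a donor–acceptor cyclopropane, and the C5–O1H arm on C4 is placed to close a five-membered ring onto C2. The helpers are the silyl mask on the phenol (the trigger), the ketone level (removed in step 8) and the three-membered ring (consumed in the key step).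
3. Forward order: the cyclopropane is made first by an organocatalytic Michael-initiated ring closure; its carbonyl groups are adjusted; the three-membered ring is then traded for the oxolane by strain-release ring expansion; ketone reduction and debenzylation finish the route.
4. Stereochemistry: C3 comes from the prolinol-catalysed cyclopropanation; C2 and C4 are set relative to C3 under thermodynamic control in the ring expansion (all-trans oxolane); the carbinol centre comes from a reagent-controlled oxazaborolidine reduction that the Felkin–Anh preference of the ketone should reinforce.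

Key step: step 7

Assumption: 3 is taken as commercially available; 6, 7 and 8 are expected as mixtures of epimers at the quaternary cyclopropane carbon (7 also at the carbinol carbon), which has no consequence because the carbinol is oxidised in step 6 and the quaternary carbon becomes planar in step 7.

Step 1
Reactants: 1 (E)-3-(4-hydroxy-3-methoxyphenyl)prop-2-enal (coniferaldehyde)
Product: 2 (E)-3-[4-(tert-butyldimethylsilyloxy)-3-methoxyphenyl]prop-2-enal
Conditions: TBSCl (1.2 equiv), imidazole (2 equiv), CH2Cl2, 0 °C to 25 °C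
Reagents that add atoms: tert-butyldimethylsilyl chloride (TBSCl), CC(C)(C)[Si](C)(C)Cl
Why: Standard imidazole-assisted silylation of a phenol; the enal is untouched and the aryl silyl ether later serves as the fluoride-releasable trigger.

Step 2
Reactants: 3 1-[3,4-bis(benzyloxy)phenyl]ethan-1-one
Product: 4 ethyl 3-[3,4-bis(benzyloxy)phenyl]-3-oxopropanoate
Conditions: NaH (2.5 equiv), diethyl carbonate (3 equiv), THF, 65 °C; AcOH quench
Reagents that add atoms: diethyl carbonate, CCOC(=O)OCC
Why: Crossed Claisen condensation of the methyl ketone enolate with a non-enolisable carbonate; deprotonation of the β-keto ester drives the acylation and the benzyl ethers are inert to NaH.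

Step 3
Reactants: 4 ethyl 3-[3,4-bis(benzyloxy)phenyl]-3-oxopropanoate
Product: 5 ethyl 3-[3,4-bis(benzyloxy)phenyl]-2-bromo-3-oxopropanoate (racemic)
Conditions: NBS (1.0 equiv), NH4OAc (10 mol %), Et2O, 25 °C
Reagents that add atoms: N-bromosuccinimide (NBS), O=C1CCC(=O)N1Br
Why: Electrophilic α-bromination of the enol of a β-keto ester; one equivalent should stop at the monobromide, which is used as the racemate.

Step 4
Reactants: 2 (E)-3-[4-(tert-butyldimethylsilyloxy)-3-methoxyphenyl]prop-2-enal; 5 ethyl 3-[3,4-bis(benzyloxy)phenyl]-2-bromo-3-oxopropanoate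
Product: 6 ethyl (2R,3S)-1-[3,4-bis(benzyloxy)benzoyl]-3-[4-(tert-butyldimethylsilyloxy)-3-methoxyphenyl]-2-formylcyclopropane-1-carboxylate
Conditions: (S)-2-[diphenyl(trimethylsilyloxy)methyl]pyrrolidine (20 mol %), 2,6-lutidine (1.2 equiv), CH2Cl2, 0 °C to 25 °C
Reagents that add atoms: none
Why: Iminium–enamine Michael-initiated ring closure (organocatalytic cyclopropanation of enals with α-bromo 1,3-dicarbonyl compounds); the CPh2(OSiMe3) group shields one face of the iminium ion so the bromo keto ester adds to the β-carbon from the open face, and the enamine then displaces bromide in a 3-exo-tet closure that places the formyl group trans to the aryl group, which fixes the formyl-bearing carbon (future C3), the only centre carried through to the target.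

Step 5
Reactants: 6 ethyl (2R,3S)-1-[3,4-bis(benzyloxy)benzoyl]-3-[4-(tert-butyldimethylsilyloxy)-3-methoxyphenyl]-2-formylcyclopropane-1-carboxylate
Product: 7 [(2R,3S)-1-{[3,4-bis(benzyloxy)phenyl](hydroxy)methyl}-3-[4-(tert-butyldimethylsilyloxy)-3-methoxyphenyl]cyclopropane-1,2-diyl]dimethanol
Conditions: iBu2AlH (8 equiv), CH2Cl2, −78 °C to 25 °C; aqueous potassium sodium tartrate work-up
Reagents that add atoms: none
Why: Exhaustive hydride reduction of aldehyde, ketone and ester; the aryl silyl ether and benzyl ethers are stable to iBu2AlH, the cyclopropane loses its acceptors and cannot open, and the carbinol centre formed without control is removed in step 6.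

Step 6
Reactants: 7 [(2R,3S)-1-{[3,4-bis(benzyloxy)phenyl](hydroxy)methyl}-3-[4-(tert-butyldimethylsilyloxy)-3-methoxyphenyl]cyclopropane-1,2-diyl]dimethanol
Product: 8 [3,4-bis(benzyloxy)phenyl]{(2R,3S)-3-[4-(tert-butyldimethylsilyloxy)-3-methoxyphenyl]-1,2-bis(hydroxymethyl)cyclopropyl}methanone
Conditions: MnO2 (activated, 15 equiv), CH2Cl2, 25 °C
Reagents that add atoms: none
Why: MnO2 oxidation selective for the benzylic, cyclopropyl-activated secondary alcohol over the two primary alcohols; it restores the acceptor needed for step 7.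

Step 7
Reactants: 8 [3,4-bis(benzyloxy)phenyl]{(2R,3S)-3-[4-(tert-butyldimethylsilyloxy)-3-methoxyphenyl]-1,2-bis(hydroxymethyl)cyclopropyl}methanone
Product: 11 [3,4-bis(benzyloxy)phenyl][(3S,4R,5S)-5-(4-hydroxy-3-methoxyphenyl)-4-(hydroxymethyl)oxolan-3-yl]methanone, via free phenoxide 9 (not isolated), via para-quinone methide enolate 10 (not isolated)
Conditions: Bu4NF (1.3 equiv), THF, 0 °C to 50 °C; then AcOH (1.5 equiv)
Reagents that add atoms: none
Why: Proposed new method: fluoride unmasks the phenol, and in phenoxide 9 the para-oxygen pushes through the guaiacyl ring into the aryl-bearing cyclopropane carbon (future C2) while the aroyl group on the quaternary carbon (future C4) pulls, so the strained C2–C4 bond should break heterolytically to the para-quinone methide enolate 10; the hydroxymethyl oxygen on C4 (O1) then adds to the methide carbon and the enolate is protonated on carbon, a net isomerisation driven by release of cyclopropane strain and by rearomatisation. The closest known reaction types are the Cloke–Wilson rearrangement of cyclopropyl ketones, the base- or fluoride-triggered opening of donor–acceptor cyclopropanes with a hydroxyaryl or silyloxyaryl donor to quinone methides, and the oxa-1,6-addition of alcohols to para-quinone methides used in biomimetic lignan cyclisations; what is new is the single ketone acceptor and the use of a hydroxyl on the acceptor carbon as internal nucleophile. The oxolane closes in a 5-exo-trig mode, O1 attacking the exocyclic methide carbon. C3 (CH2OH) is not touched and controls both new centres: C2 is set trans to it in the ring closure, which is correctable because the addition is reversible through the quinone methide, and C4 is set trans to it by enolisation and reprotonation next to the ketone, so the all-trans oxolane is expected from either epimer of 8. The step needs cleavage of the C2–C4 and not the C2–C3 cyclopropane bond, secured because only C4 carries an anion-stabilising group, and it needs O1 to win over the other nucleophiles, secured because the C3 hydroxymethyl could only form an oxetane and the enolate oxygen gives a reversibly formed, less stable dihydrofuran enol ether. The benzyl ethers keep the second ring from becoming a phenoxide that would switch off the acceptor.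

Step 8
Reactants: 11 [3,4-bis(benzyloxy)phenyl][(3S,4R,5S)-5-(4-hydroxy-3-methoxyphenyl)-4-(hydroxymethyl)oxolan-3-yl]methanone
Product: 12 4-[(2S,3R,4S)-4-{(R)-[3,4-bis(benzyloxy)phenyl](hydroxy)methyl}-3-(hydroxymethyl)oxolan-2-yl]-2-methoxyphenol
Conditions: (S)-2-methyl-CBS-oxazaborolidine (20 mol %), BH3·SMe2 (4 equiv), THF, −20 °C; MeOH quench
Reagents that add atoms: none
Why: Corey–Bakshi–Shibata reduction; with the aryl group as the large substituent the (S)-catalyst should deliver hydride to the Si face and give the (R)-carbinol, and the Felkin–Anh model with ring C3 as the large α-substituent predicts the same face; the excess borane covers the phenol and the primary alcohol.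

Step 9
Reactants: 12 4-[(2S,3R,4S)-4-{(R)-[3,4-bis(benzyloxy)phenyl](hydroxy)methyl}-3-(hydroxymethyl)oxolan-2-yl]-2-methoxyphenol
Product: 13 4-{(R)-hydroxy[(3S,4R,5S)-5-(4-hydroxy-3-methoxyphenyl)-4-(hydroxymethyl)oxolan-3-yl]methyl}benzene-1,2-diol
Conditions: H2 (1 atm), 10% Pd/C, EtOAc/MeOH, 25 °C, stopped at full debenzylation
Reagents that add atoms: none
Why: Hydrogenolysis of the two aryl benzyl ethers, which under neutral conditions at 1 atm should be much faster than cleavage of the benzylic C–O bonds of the oxolane and the carbinol.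

**Compound list**
1 | (E)-3-(4-hydroxy-3-methoxyphenyl)prop-2-enal (coniferaldehyde) | COc1cc(/C=C/C=O)ccc1O | starting material
2 | (E)-3-[4-(tert-butyldimethylsilyloxy)-3-methoxyphenyl]prop-2-enal | COc1cc(/C=C/C=O)ccc1O[Si](C)(C)C(C)(C)C | intermediate
3 | 1-[3,4-bis(benzyloxy)phenyl]ethan-1-one | CC(=O)c1ccc(OCc2ccccc2)c(OCc2ccccc2)c1 | starting material
4 | ethyl 3-[3,4-bis(benzyloxy)phenyl]-3-oxopropanoate | CCOC(=O)CC(=O)c1ccc(OCc2ccccc2)c(OCc2ccccc2)c1 | intermediate
5 | ethyl 3-[3,4-bis(benzyloxy)phenyl]-2-bromo-3-oxopropanoate (racemic) | CCOC(=O)C(Br)C(=O)c1ccc(OCc2ccccc2)c(OCc2ccccc2)c1 | intermediate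
6 | ethyl (2R,3S)-1-[3,4-bis(benzyloxy)benzoyl]-3-[4-(tert-butyldimethylsilyloxy)-3-methoxyphenyl]-2-formylcyclopropane-1-carboxylate (formyl trans to aryl; both C1 epimers) | COc1cc([C@@H]2[C@@H](C=O)C2(C(=O)OCC)C(=O)c2ccc(OCc3ccccc3)c(OCc3ccccc3)c2)ccc1O[Si](C)(C)C(C)(C)C | intermediate
7 | [(2R,3S)-1-{[3,4-bis(benzyloxy)phenyl](hydroxy)methyl}-3-[4-(tert-butyldimethylsilyloxy)-3-methoxyphenyl]cyclopropane-1,2-diyl]dimethanol (epimers at C1 and at the carbinol carbon) | COc1cc([C@@H]2[C@@H](CO)C2(CO)C(O)c2ccc(OCc3ccccc3)c(OCc3ccccc3)c2)ccc1O[Si](C)(C)C(C)(C)C | intermediate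
8 | [3,4-bis(benzyloxy)phenyl]{(2R,3S)-3-[4-(tert-butyldimethylsilyloxy)-3-methoxyphenyl]-1,2-bis(hydroxymethyl)cyclopropyl}methanone (both C1 epimers) | COc1cc([C@@H]2[C@@H](CO)C2(CO)C(=O)c2ccc(OCc3ccccc3)c(OCc3ccccc3)c2)ccc1O[Si](C)(C)C(C)(C)C | intermediate
9 | [3,4-bis(benzyloxy)phenyl][(2R,3S)-3-(4-hydroxy-3-methoxyphenyl)-1,2-bis(hydroxymethyl)cyclopropyl]methanone, present as its tetrabutylammonium phenoxide | COc1cc([C@@H]2[C@@H](CO)C2(CO)C(=O)c2ccc(OCc3ccccc3)c(OCc3ccccc3)c2)ccc1O | intermediate
10 | 4-[(2R)-4-[3,4-bis(benzyloxy)phenyl]-4-hydroxy-2,3-bis(hydroxymethyl)but-3-en-1-ylidene]-2-methoxycyclohexa-2,5-dien-1-one, present as its enolate | COC1=CC(=C[C@@H](CO)C(CO)=C(O)c2ccc(OCc3ccccc3)c(OCc3ccccc3)c2)C=CC1=O | intermediate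
11 | [3,4-bis(benzyloxy)phenyl][(3S,4R,5S)-5-(4-hydroxy-3-methoxyphenyl)-4-(hydroxymethyl)oxolan-3-yl]methanone | COc1cc([C@H]2OC[C@@H](C(=O)c3ccc(OCc4ccccc4)c(OCc4ccccc4)c3)[C@@H]2CO)ccc1O | intermediate
12 | 4-[(2S,3R,4S)-4-{(R)-[3,4-bis(benzyloxy)phenyl](hydroxy)methyl}-3-(hydroxymethyl)oxolan-2-yl]-2-methoxyphenol | COc1cc([C@H]2OC[C@@H]([C@@H](O)c3ccc(OCc4ccccc4)c(OCc4ccccc4)c3)[C@@H]2CO)ccc1O | intermediate
13 | 4-{(R)-hydroxy[(3S,4R,5S)-5-(4-hydroxy-3-methoxyphenyl)-4-(hydroxymethyl)oxolan-3-yl]methyl}benzene-1,2-diol | COc1cc([C@H]2OC[C@@H]([C@@H](O)c3ccc(O)c(O)c3)[C@@H]2CO)ccc1O | target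

**Total step count:** 9. **Longest linear sequence:** 8 steps (from 3: steps 2 to 9).

**Steps most likely to fail**

Step 7 (proposed new method). The single aroyl acceptor may not polarise the cyclopropane bond enough for heterolysis at a useful temperature. The quinone methide may also tautomerise to a vinylphenol, with loss of the C3 centre, before the hydroxyl closes, and equilibration next to the ketone may stay incomplete. The fallback uses known chemistry and sets out from 8. SmI2 (THF/MeOH, −78 °C) should cleave the same cyclopropane bond reductively through the ketyl radical anion, opening toward the benzylic radical, to give the ring-opened ketone (3R)-1-[3,4-bis(benzyloxy)phenyl]-4-[4-(tert-butyldimethylsilyloxy)-3-methoxyphenyl]-2,3-bis(hydroxymethyl)butan-1-one F1. Buffered Bu4NF/AcOH (THF, 0 °C) should then free the phenol to give (3R)-1-[3,4-bis(benzyloxy)phenyl]-4-(4-hydroxy-3-methoxyphenyl)-2,3-bis(hydroxymethyl)butan-1-one F2. DDQ (CH2Cl2, 0 °C) should oxidise the 4-hydroxybenzyl position to the quinone methide, which the hydroxymethyl next to the ketone closes in the same 5-exo mode (the known biomimetic oxidative cyclisation), and brief Et3N treatment should equilibrate the centre next to the ketone. The route is rejoined at 11.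

Step 4. Conjugate addition to the electron-rich enal may be slow, the catalyst may be N-alkylated by the bromide, ring closure may go through oxygen instead of carbon, and facial selectivity may be lower than with malonates. The fallback sets out from 2. The same aminocatalytic cyclopropanation with diethyl bromomalonate, the best-precedented partner, should give diethyl (2R,3S)-3-[4-(tert-butyldimethylsilyloxy)-3-methoxyphenyl]-2-formylcyclopropane-1,1-dicarboxylate F3. NaBH4 (MeOH, 0 °C) reduces the aldehyde, and the alcohol lactonises onto the cis ester to give ethyl (1S,5R,6S)-6-[4-(tert-butyldimethylsilyloxy)-3-methoxyphenyl]-2-oxo-3-oxabicyclo[3.1.0]hexane-1-carboxylate (aryl exo) F4. One equivalent of the aryllithium from 4-bromo-1,2-bis(benzyloxy)benzene and n-BuLi (THF, −78 °C) should add once to the lactone carbonyl to give ethyl (1R,2R,3S)-1-[3,4-bis(benzyloxy)benzoyl]-3-[4-(tert-butyldimethylsilyloxy)-3-methoxyphenyl]-2-(hydroxymethyl)cyclopropane-1-carboxylate (aroyl cis to the hydroxymethyl group) F5; addition to the ester instead would lead to the same triol after reduction. iBu2AlH as in step 5 then gives 7, where the route is rejoined.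

Step 6. The cyclopropylmethyl primary alcohols may be oxidised in competition, or the hindered carbinol may react sluggishly. The fallback sets out from 7. TBSCl (2.2 equiv) and imidazole (DMF, 0 °C) should silylate only the two primary alcohols to give [3,4-bis(benzyloxy)phenyl]{(2R,3S)-1,2-bis[(tert-butyldimethylsilyloxy)methyl]-3-[4-(tert-butyldimethylsilyloxy)-3-methoxyphenyl]cyclopropyl}methanol F6. Dess–Martin periodinane (NaHCO3, CH2Cl2) oxidises the remaining secondary alcohol to [3,4-bis(benzyloxy)phenyl]{(2R,3S)-1,2-bis[(tert-butyldimethylsilyloxy)methyl]-3-[4-(tert-butyldimethylsilyloxy)-3-methoxyphenyl]cyclopropyl}methanone F7. F7 is taken into the conditions of step 7 with 3.5 equiv of Bu4NF, which removes all three silyl groups before the ring expansion, and the route is rejoined at 11.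

**Further compounds**
F1 | step 7 | (3R)-1-[3,4-bis(benzyloxy)phenyl]-4-[4-(tert-butyldimethylsilyloxy)-3-methoxyphenyl]-2,3-bis(hydroxymethyl)butan-1-one (C2 epimers) | COc1cc(C[C@@H](CO)C(CO)C(=O)c2ccc(OCc3ccccc3)c(OCc3ccccc3)c2)ccc1O[Si](C)(C)C(C)(C)C
F2 | step 7 | (3R)-1-[3,4-bis(benzyloxy)phenyl]-4-(4-hydroxy-3-methoxyphenyl)-2,3-bis(hydroxymethyl)butan-1-one (C2 epimers) | COc1cc(C[C@@H](CO)C(CO)C(=O)c2ccc(OCc3ccccc3)c(OCc3ccccc3)c2)ccc1O
F3 | step 4 | diethyl (2R,3S)-3-[4-(tert-butyldimethylsilyloxy)-3-methoxyphenyl]-2-formylcyclopropane-1,1-dicarboxylate | COc1cc([C@@H]2[C@@H](C=O)C2(C(=O)OCC)C(=O)OCC)ccc1O[Si](C)(C)C(C)(C)C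
F4 | step 4 | ethyl (1S,5R,6S)-6-[4-(tert-butyldimethylsilyloxy)-3-methoxyphenyl]-2-oxo-3-oxabicyclo[3.1.0]hexane-1-carboxylate (aryl exo) | COc1cc([C@@H]2[C@H]3COC(=O)[C@@]23C(=O)OCC)ccc1O[Si](C)(C)C(C)(C)C
F5 | step 4 | ethyl (1R,2R,3S)-1-[3,4-bis(benzyloxy)benzoyl]-3-[4-(tert-butyldimethylsilyloxy)-3-methoxyphenyl]-2-(hydroxymethyl)cyclopropane-1-carboxylate (aroyl cis to hydroxymethyl) | COc1cc([C@@H]2[C@@H](CO)[C@@]2(C(=O)OCC)C(=O)c2ccc(OCc3ccccc3)c(OCc3ccccc3)c2)ccc1O[Si](C)(C)C(C)(C)C
F6 | step 6 | [3,4-bis(benzyloxy)phenyl]{(2R,3S)-1,2-bis[(tert-butyldimethylsilyloxy)methyl]-3-[4-(tert-butyldimethylsilyloxy)-3-methoxyphenyl]cyclopropyl}methanol (epimers at C1 and at the carbinol carbon) | COc1cc([C@@H]2[C@@H](CO[Si](C)(C)C(C)(C)C)C2(CO[Si](C)(C)C(C)(C)C)C(O)c2ccc(OCc3ccccc3)c(OCc3ccccc3)c2)ccc1O[Si](C)(C)C(C)(C)C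
F7 | step 6 | [3,4-bis(benzyloxy)phenyl]{(2R,3S)-1,2-bis[(tert-butyldimethylsilyloxy)methyl]-3-[4-(tert-butyldimethylsilyloxy)-3-methoxyphenyl]cyclopropyl}methanone (both C1 epimers) | COc1cc([C@@H]2[C@@H](CO[Si](C)(C)C(C)(C)C)C2(CO[Si](C)(C)C(C)(C)C)C(=O)c2ccc(OCc3ccccc3)c(OCc3ccccc3)c2)ccc1O[Si](C)(C)C(C)(C)C
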